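**Retrosynthetic overview**

- The target is a trans-fused eudesmane (rings A and B, 5α-H, 10β-CH3, 7β-isopropyl). Its 3α,4β-diol is traced back to a C3=C4 alkene through an α-epoxide opened diaxially at C4 with help from the 1,3-diaxial 6β-benzoate; the benzoate comes from a 6β-alcohol and that from a C6 ketone.
- The strategy rests on one feature: once the C5–C10 fusion bond is removed, the perimeter C1–C10 (CH3 on C4 and on C10, the C3 branch on C7, oxygen on C6 flanked by C5 and C7, alkene-level C3/C4) is the achiral ten-membered ketone germacrone counted in the reverse sense. Germacrone C8=O is C6, C9 is C5, the 1(10)-alkene is C3=C4, C4 is C10 and C7 remains C7.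
- Key disconnection C5–C10: a C5 dienolate alkylated across the ring by a C9–C10 oxirane, which is made by catalytic asymmetric epoxidation of germacrone and carries all absolute stereochemistry.
- Ring order: the ten-membered ring is bought; rings A and B are closed together by the one C5–C10 bond; later only a transient C3–C4 oxirane and a transient dioxanylium ring (C4–O–C–O–C6) are formed and opened. Eudesmane numbering is used for all compounds, the ten-membered ones included.

Key step: step 2

Assumption: by the spiro transition-state model for E-trisubstituted alkenes, the L-series ketone catalyst (enantiomer of the usual D-fructose-derived one) should deliver the (4S,5S) oxirane; if the ten-membered ring reversed this sense, the D-series ketone would be used in the same step.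

**Route**

Step 1
Reactants: 1 germacrone
Product: 2 (4S,5S)-germacrone 4,5-epoxide
Conditions: 1,2:4,5-di-O-isopropylidene-β-L-erythro-2,3-hexodiulo-2,6-pyranose (0.3 equiv), KHSO5 (as Oxone, 2KHSO5·KHSO4·K2SO4), K2CO3, Bu4NHSO4 (cat.), MeCN–CH2(OMe)2/aq Na2B4O7 buffer (pH ca. 10), −5 to 0 °C, stopped short of full conversion
Reagents that add atoms: potassium peroxymonosulfate, [K+].[O-]S(=O)(=O)OO
Why: Shi-type asymmetric epoxidation through a chiral dioxirane, in which the electrophilic oxidant should take the most electron-rich alkene (trisubstituted and remote from the carbonyl, whereas C3=C4 is β,γ to the ketone and the enone alkene is electron-poor) and the catalyst chooses the enantioface of the E-alkene exposed on the ring periphery while the ring conformers interconvert, which sets both oxirane centres.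

Step 2
Reactants: 2 (4S,5S)-germacrone 4,5-epoxide
Product: 5 9β-hydroxyeudesma-3,7(11)-dien-6-one, via conjugated enone isomer 3 (not isolated), via dipotassium dienolate 4 (not isolated)
Conditions: KOtBu (3 equiv), THF–tBuOH, 0 °C to rt, Ar; then cannulated into cold aq AcOH, 0 °C
Reagents that add atoms: none
Why: This is a transannular enolate alkylation by an epoxide, the base-induced decalin-forming cyclisation known for epoxygermacranones: KOtBu removes the doubly activated C5–H, and since ring A cannot hold a trans double bond, C3=C4 first moves by reversible proton transfer through the conjugated C4=C5 enone 3 and returns as the extended dienolate with C2 and C5 cis, whose α-carbon C5 then displaces the oxirane oxygen from the tertiary C10 with inversion. The one new C5–C10 bond closes ring A in a 6-exo-tet mode (the oxygen departs onto C9, outside ring A) and ring B in a 6-endo-tet mode (both oxirane carbons end up in ring B), through a chair–chair, decalin-like array in which the rear of the C10–O bond faces C5 across the ring. C10 is fixed by that inversion and therefore by the (4S,5S) oxirane, C9 keeps its oxygen (9β, equatorial), and C5 is set when the resting dienolate 4 is quenched under kinetic control by protonation at C5 anti to the axial C10 methyl, which should give the trans fusion and leave the alkene at C3=C4. The step needs C5-to-C10 closure in preference to C5-to-C9 closure (5/7 skeleton), O-alkylation and attack from C3: the cross-ring geometry and the strain-free 6/6 transition state favour C10, attack from C3 would make a four-membered ring, O-alkylation would leave a bridgehead enol ether, and dienolates alkylate at the α-carbon. The C7 isopropylidene leaves no α-hydrogen on the other flank of C6, so only this enolate family forms, and the potassium ion on the peripheral oxirane oxygen weakens the more substituted C10–O bond.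

Step 3
Reactants: 5 9β-hydroxyeudesma-3,7(11)-dien-6-one
Product: 7 9β-hydroxyeudesm-3-en-6-one, via dilithium enolate 6 (not isolated)
Conditions: Li (2.5 equiv), NH3(l)–THF, −78 °C, 5 added last; isoprene, then solid NH4Cl, −78 °C
Reagents that add atoms: none
Why: Dissolving-metal (Birch-type) conjugate reduction touches only the α,β-unsaturated ketone (the isolated C3=C4 alkene is inert), C11 takes its proton from the C9 hydroxyl or ammonia, and C7 is set on quench by axial protonation of enolate 6 from the α face, which places the isopropyl group equatorial (β), also the more stable epimer.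

Step 4
Reactants: 7 9β-hydroxyeudesm-3-en-6-one
Product: 8 O-(6-oxoeudesm-3-en-9β-yl) O-phenyl carbonothioate
Conditions: PhOC(S)Cl, pyridine, DMAP (cat.), CH2Cl2, 0 °C to rt
Reagents that add atoms: O-phenyl chlorothionoformate, S=C(Cl)Oc1ccccc1
Why: Thioacylation of the equatorial secondary C9 alcohol (first stage of a Barton–McCombie deoxygenation) under a mild amine base at or below room temperature, chosen so that the acidic C5–H is left alone and C3=C4 stays out of conjugation.

Step 5
Reactants: 8 O-(6-oxoeudesm-3-en-9β-yl) O-phenyl carbonothioate
Product: 9 eudesm-3-en-6-one (5α-H, 7β-isopropyl)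
Conditions: Bu3SnH, AIBN (cat.), toluene, 90 °C, degassed
Reagents that add atoms: none
Why: Barton–McCombie radical deoxygenation, in which the stannyl radical adds to sulfur, β-scission frees the secondary C9 radical and this takes hydrogen from Bu3SnH; the neutral conditions spare the β,γ-unsaturated ketone and the C9 stereocentre disappears.

Step 6
Reactants: 9 eudesm-3-en-6-one
Product: 10 eudesm-3-en-6β-ol
Conditions: LiAlH4, THF, −78 °C; then H2O
Reagents that add atoms: none
Why: Substrate-controlled hydride reduction of the ketone, in which the β (axial) approach to C6 is blocked by the syn-axial C10 methyl so hydride enters from the α face and the axial 6β-alcohol should result, as in 6-oxo-5α-steroids; the fast reduction at low temperature should outrun enolisation toward C5.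

Step 7
Reactants: 10 eudesm-3-en-6β-ol; 11 benzoyl chloride
Product: 12 6β-benzoyloxyeudesm-3-ene
Conditions: BzCl, DMAP (0.2 equiv), pyridine, 50 °C
Reagents that add atoms: benzoyl chloride (compound 11), O=C(Cl)c1ccccc1
Why: DMAP-catalysed acylation of the hindered axial alcohol through the N-benzoylpyridinium ion, which touches no stereocentre and is placed before the epoxidation so that no hydroxyl-directed β-epoxidation can occur and the participating group is in place.

Step 8
Reactants: 12 6β-benzoyloxyeudesm-3-ene
Product: 13 3α,4α-epoxy-6β-benzoyloxyeudesmane
Conditions: mCPBA, CH2Cl2, 0 °C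
Reagents that add atoms: 3-chloroperoxybenzoic acid, OOC(=O)c1cccc(Cl)c1
Why: Prilezhaev epoxidation (concerted syn oxygen transfer) from the α face, because the β face of C3=C4 is screened by the axial C10 methyl and the axial C6 benzoate, which sets C3 and C4 with the oxirane oxygen α.

Step 9
Reactants: 13 3α,4α-epoxy-6β-benzoyloxyeudesmane
Product: 15 3α,4β-dihydroxy-6β-benzoyloxyeudesmane (CNP0187831.1), via dioxanylium perchlorate 14 (not isolated)
Conditions: HClO4 (70% aq, cat.), THF–H2O, 0 °C to rt
Reagents that add atoms: water, O
Why: Acid-catalysed epoxide opening with neighbouring-group participation, in which the protonated oxirane is opened at the tertiary C4 from the β face by the carbonyl oxygen of the 1,3-diaxial C6 benzoate (trans-diaxial, Fürst–Plattner mode; inversion at C4, C3–O retained as 3α-OH) to give ion 14, water adds to its cationic carbon, and the tetrahedral adduct collapses with the benzoyl group on the secondary O6, leaving the tertiary 4β-OH free.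

**Compound list**

1 | germacrone, (1(10)E,4E)-germacra-1(10),4,7(11)-trien-8-one | C/C1=C\CC(=C(C)C)C(=O)C/C(C)=C/CC1 | starting material
2 | (4S,5S)-germacrone 4,5-epoxide (trans-oxirane on eudesmane C10 and C9) | C[C@]12CC/C=C(\C)CC(=O)C(=C(C)C)C[C@@H]1O2 | intermediate
3 | (4S,5S,9Z)-4,5-epoxygermacra-7(11),9-dien-8-one (conjugated C4=C5 enone isomer of 2; the geometry of this alkene is immaterial) | C[C@]12CCC/C(C)=C\C(=O)C(=C(C)C)C[C@@H]1O2 | intermediate (not isolated)
4 | dipotassium 9β-oxidoeudesma-3,5,7(11)-trien-6-olate | CC(C)=C1C[C@H]([O-])[C@@]2(C)CCC=C(C)C2=C1[O-].[K+].[K+] | intermediate (not isolated)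
5 | 9β-hydroxyeudesma-3,7(11)-dien-6-one (5α-H, 10β-CH3) | CC(C)=C1C[C@H](O)[C@@]2(C)CCC=C(C)[C@@H]2C1=O | intermediate
6 | dilithium 9β-oxidoeudesma-3,6-dien-6-olate (5α-H) | CC(C)C=1C[C@H]([O-])[C@@]2(C)CCC=C(C)[C@@H]2C=1[O-].[Li+].[Li+] | intermediate (not isolated)
7 | 9β-hydroxyeudesm-3-en-6-one (5α-H, 7β-isopropyl) | CC(C)[C@@H]1C[C@H](O)[C@@]2(C)CCC=C(C)[C@@H]2C1=O | intermediate
8 | O-(6-oxoeudesm-3-en-9β-yl) O-phenyl carbonothioate | CC(C)[C@@H]1C[C@H](OC(=S)Oc3ccccc3)[C@@]2(C)CCC=C(C)[C@@H]2C1=O | intermediate
9 | eudesm-3-en-6-one (5α-H, 7β-isopropyl) | CC(C)[C@@H]1CC[C@@]2(C)CCC=C(C)[C@@H]2C1=O | intermediate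
10 | eudesm-3-en-6β-ol | CC(C)[C@@H]1CC[C@@]2(C)CCC=C(C)[C@@H]2[C@@H]1O | intermediate
11 | benzoyl chloride | O=C(Cl)c1ccccc1 | starting material
12 | 6β-benzoyloxyeudesm-3-ene | CC(C)[C@@H]1CC[C@@]2(C)CCC=C(C)[C@@H]2[C@@H]1OC(=O)c1ccccc1 | intermediate
13 | 3α,4α-epoxy-6β-benzoyloxyeudesmane | CC(C)[C@@H]1CC[C@@]2(C)CC[C@H]3O[C@@]3(C)[C@@H]2[C@@H]1OC(=O)c1ccccc1 | intermediate
14 | 2-phenyl-1,3-dioxan-2-ylium perchlorate bridging O4β and O6β of 3α-hydroxyeudesmane | CC(C)[C@@H]1CC[C@@]2(C)CC[C@@H](O)[C@](C)(O3)[C@@H]2[C@@H]1O[C+]3c1ccccc1.[O-]Cl(=O)(=O)=O | intermediate (not isolated)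
15 | 3α,4β-dihydroxy-6β-benzoyloxyeudesmane (CNP0187831.1) | CC(C)[C@@H]1CC[C@@]2(C)CC[C@@H](O)[C@](C)(O)[C@@H]2[C@@H]1OC(=O)c1ccccc1 | target

**Step count and risks**

Total step count: 9. Longest linear sequence: 9 steps (1 to 15).

Steps most likely to fail:

1. Step 2. The dienolate may open the tertiary C10–O bond too slowly, so that base-induced isomerisation of the oxirane to an allylic alcohol or mere conjugation of the ten-membered enone takes over; the quench may also deliver the proton to C3 and move the alkene into conjugation. The fallback sets out from 2 and returns at 5. It replaces the anionic displacement by a Lewis-acid-promoted, cation-like opening, that is, an epoxide-initiated cyclisation terminated by a silyl enol ether (Mukaiyama type), for which the tertiary C10 is the electronically preferred site. Compound 2 would be isomerised with DBU in CH2Cl2 to the conjugated enone 3, now isolated. Enone 3 would be γ-deprotonated with slightly less than one equivalent of KHMDS in THF (−78 to −30 °C, equilibration through the residual ketone) and the thermodynamic dienolate trapped with TBSCl as the (3Z)-tert-butyldimethylsilyl dienol ether of the epoxy ketone F1. MeAlCl2 in CH2Cl2 at −78 °C would then ionise the oxirane at C10, C5 of the dienol ether would close rings A and B, and loss of the silyl group with aqueous work-up would give 5. Any cis-fused material could be corrected by the enolisation and kinetic protonation of step 2.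

2. Step 1. Site selection between the two ring alkenes or facial selection by the dioxirane may be poor on a conformationally mobile ten-membered ring, and over-oxidation to a bis-epoxide is possible. The fallback sets out from 1 and returns at 2. It gives up catalyst control for resolution: mCPBA in CH2Cl2 at 0 °C should oxidise the same electron-rich alkene and give 2 together with its mirror image, (4R,5R)-germacrone 4,5-epoxide F2. The two would be separated on a preparative chiral stationary phase (cellulose carbamate type), F2 discarded, and 2 carried into step 2.

3. Step 4. Acylation of the neopentyl-type C9 carbinol may be slow, and during it the amine base may remove the doubly activated C5–H, so that C3=C4 migrates into conjugation with the C6 ketone or C5 epimerises. The fallback sets out from 7 and returns at 10. It changes the order so that the ketone is gone before any basic or thermal step: LiAlH4 in THF at −78 °C would reduce 7 from the α face to eudesm-3-ene-6β,9β-diol F3. The equatorial C9 hydroxyl would then be thioacylated selectively with PhOC(S)Cl and pyridine (the axial C6 hydroxyl is screened by the C10 methyl and the C7 isopropyl) to give O-(6β-hydroxyeudesm-3-en-9β-yl) O-phenyl carbonothioate F4. Bu3SnH and AIBN in toluene would then give 10.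

**Further compounds**

F1 | step 2 | (3Z)-tert-butyldimethylsilyl dienol ether of (4S,5S)-germacrone 4,5-epoxide (C3=C4–C5=C6–OSi, C2 and C5 cis) | C[C@]12CC/C=C(/C)\C=C(/O[Si](C)(C)C(C)(C)C)C(=C(C)C)C[C@@H]1O2
F2 | step 1 | (4R,5R)-germacrone 4,5-epoxide | C[C@@]12CC/C=C(\C)CC(=O)C(=C(C)C)C[C@H]1O2
F3 | step 4 | eudesm-3-ene-6β,9β-diol | CC(C)[C@@H]1C[C@H](O)[C@@]2(C)CCC=C(C)[C@@H]2[C@@H]1O
F4 | step 4 | O-(6β-hydroxyeudesm-3-en-9β-yl) O-phenyl carbonothioate | CC(C)[C@@H]1C[C@H](OC(=S)Oc3ccccc3)[C@@]2(C)CCC=C(C)[C@@H]2[C@@H]1O
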